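Decide first which to double on Friday's flask: the gas or the solid.

in all of them: solid substrate 0.010 M; gas phase 0.67 mM (held)
- Friday's: protic impurity 0.50 mM; the very flask that is asked about, followed so far
- Monday's: protic impurity 0.25 mM; run made earlier
- flask: protic impurity 0.500 mM; time 20 min

Friday's run (percent of the solid substrate charged)

| time / s | target / % | solid substrate / % |
|---|---|---|
| 10.0 | 0 | 96.4 |
| 25.0 | 0.2 | 90.8 |
| 40.0 | 0.3 | 85.7 |
| 60.0 | 0.3 | 80.8 |
| 90.0 | 0.9 | 74.9 |

Monday's run (percent of the solid substrate charged)

| time / min | target / % | solid substrate / % |
|---|---|---|
| 0.667 | 1.4 | 87.5 |
| 2.00 | 0.2 | 71.6 |
| 4.00 | 3.7 | 62.6 |
| 6.00 | 6.8 | 59.8 |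
| 8.00 | 9.4 | 56.4 |

(each reading ± 0.5 percentage points)

- given per volume of solution although it is solid: solid substrate
- what was read earlier has a scatter of 0.5 percentage points, one standard deviation
- at the start none of the gas phase is in solution
- at the start none of the solid substrate is in solution

* target at 20 min, in percent of the solid substrate charged
* concentration of dissolved gas in solution at 10 min, in percent of saturation
* the change that raises the amount of target at 20 min, in percent of the solid substrate charged most ("none" if none brings more than 2 percentage points) (east / south-east / north-east / west / none)
* amount of target at 20 min, in percent of the solid substrate charged, after south-east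

- east: doubling the transfer coefficient of the gas phase, all else as stated
- south-east: doubling the saturation concentration of gas phase, all else as stated
- north-east: doubling the dissolution coefficient of the solid substrate, all else as stated
- west: doubling the solubility of the solid substrate, all else as stated

Two colleagues disagree. The gas side reckons with gas crossing over as the brake, with dissolved gas sitting low, though it calls this unproven. The forecast is theirs: target 25%, dissolved gas 30% of saturation, best change south-east giving 47%, on the ground that “Doubling saturation doubles the rate in either regime”.

The solid side sets supply against draw. Friday's solid loses 0.216 min⁻¹ of the charge over the first reading, while Monday's target later rises by 0.0142 min⁻¹. Divide what a supply can put into an empty solution by what the reaction draws out, and time drops out. For the solid this refill ratio 15.2 is a reading. If dissolving slows in step with how full the solution is, supply meets draw with the solution short of full by about one over the ratio, 6.60%. The supply is faster than the draw, so the solid side calls the reaction in solution the rate-limiting step. Faster dissolving then has little to close. A doubled solubility raises supply and draw together and keeps the ratio, while a doubled gas saturation raises the draw without the supply and takes the ratio down to 7.60, so this side picks west. Carrying Monday's line to 20 min, with no allowance for Friday's larger impurity, gives it 26.5%, its own figure and not the forecast's.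

The dissolved gas cannot be read, but Monday's demand on it can: 0.213 min⁻¹ of saturation. By the same one over the ratio, the forecast's 30% would need a gas ratio of 1.43, and that is the region where the gas view belongs.

The flask gives 23.6% of target and dissolved gas at 98.3% of saturation. The best change is west, with 20 percentage points, against 17 points for south-east (reaching 40.4%), 1.5 points for north-east and 0.17 points for east.

    starting material + protic impurity → quenched substrate (k = 1300 L mol⁻¹ min⁻¹)
    dissolved gas + target → over-reacted product (k = 18.0 L mol⁻¹ min⁻¹)
    starting material + dissolved gas → target (k = 67.0 L mol⁻¹ min⁻¹)
    gas phase ⇌ dissolved gas, rate k4*(csat - [dissolved gas]) (kL = 16.0 min⁻¹)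
    solid substrate ⇌ starting material, rate k5*(cs5 - [starting material]) while solid is left; crystals form when [starting material] > cs5 (solubility = 3.40 mM, k = 0.750 min⁻¹)
    dissolved gas → decomposed reagent (k = 0.0440 min⁻¹)

At 20.0 min this flask makes starting material 1.00 times as fast as it uses it, and holds 32.1% of the charge, 94.5% of what the solution can hold, while the gas ratio, 16 min⁻¹ over the demand read on Monday, is 75.2. With 0.025 M of solid substrate and the rest held, supply and draw shrink alike as fractions of the larger charge, the refill ratio stays at 15.2, and scaling this flask's target by the charges gives 9.43%, against a simulated 9.43%.

Readings and results were generated by integration for an exercise, noise included.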